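Readings and results were computed with constants of no real substance; the scatter is artificial.

The constants of this reaction are unknown to you, and the noon run was made at one temperature, so you reckon from the charges and that one run.

| flask | substrate | reagent | temperature | remark | time |
|---|---|---|---|---|---|
| noon | 0.60 M | 0.32 M | 95 °C | run made earlier |  |
| amber | 0.40 M | 0.320 M | 95 °C |  | 40 min |
| red | 0.40 M | 0.320 M | 35 °C |  | 40 min |
| green | 0.40 M | 0.320 M |  | at 35 °C until 30 min, from then on at 95 °C | 40 min |
| teal | 0.40 M | 0.320 M | 65 °C |  | 40 min |

noon run (percent of the substrate charged): time / min: product / % = 0.500: 7.0; 1.33: 11.7; 2.50: 17.0; 4.00: 23.1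

(readings scatter by 0.5 percentage points)

- the analysis behind the earlier runs scatters by 0.5 percentage points, standard deviation
- the earlier runs do not show what temperature does; that part of a forecast is a guess

- which flask leads in amount of product, in percent of the substrate charged ("all alike" within 1.5 percentage points) (amber / red / green / teal / all alike)
- how much product is there at the end, in percent of the substrate charged: amber
- how much product is there at the end, in percent of the substrate charged: red
- how much product is there at the end, in percent of the substrate charged: green
- how much product is there at the end, in percent of the substrate charged: teal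

Solve the flask at both ends and join them. At the far end, if each product takes one reagent, the ceiling on product as a fraction of the substrate charged is the reagent charge divided by the substrate charge, 80.0%, the same in amber, red, green and teal. In these flasks reagent is the limiting reagent, its charge being smaller than that of substrate. At the near end, the later noon readings climb by about 0.0427 min⁻¹ as a fraction of noon's substrate charge, a value read with their scatter. Noon and amber hold the same reagent at the same temperature but differ in substrate, so I carry that fractional slope over on an assumption of my own, that the rate goes with the substrate present. At that slope the ceiling would be reached in 18.7 min, and joining the two ends with an exponential gives me 70.5% for amber at the end. For the other flasks I have the ceiling and no rate.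

The forecast uses the same ceiling and puts amber first: amber 68%, red 6%, green 43%, teal 32%. For red, green and teal it says “Temperature is a guess”. My amber figure is higher than its figure.

The flasks give amber 76.0%, red 71.5%, green 71.3% and teal 80.0%, so teal leads.

    substrate ⇌ intermediate A (K = 1.90, k = 0.0415 min⁻¹, Ea = 100 kJ mol⁻¹, ΔH = −21.0 kJ mol⁻¹)
    intermediate A ⇌ intermediate B (K = 12.0, k = 1.41 min⁻¹, Ea = 86.0 kJ mol⁻¹, ΔH = −90.0 kJ mol⁻¹)
    reagent + intermediate B → product (k = 3.55 M⁻¹ min⁻¹, Ea = 49.0 kJ mol⁻¹)
    reagent + intermediate A ⇌ intermediate C (K = 9.20 M⁻¹, k = 0.955 M⁻¹ min⁻¹, Ea = 44.0 kJ mol⁻¹, ΔH = 9.00 kJ mol⁻¹)
    (constants at 35 °C)

Teal's 80.0% stands on the ceiling with 0.0237% of its reagent left at the end, and in teal half of the turnover of the making of intermediate A from substrate up to then is done by 0.570 min, far less than the 40 min of the run. For a neighbour of teal charged with 0.080 M of reagent the ceiling is 20.0%, and that flask ends with 20.0% of product and 0% of its reagent.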